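5 questions stand here, one order and 4 shares, and they are questions about how X is divided.

| setting | zeta | theta | gamma | eta | maple | birch | elm | larch |
|---|---|---|---|---|---|---|---|---|
| D | 0.10 M | 0.050 M | 0.075 M | 0.10 M | 0.10 M | 0.10 M | 0.10 M | 0.10 M |
| G | 0.15 M | 0.15 M | 0.15 M | 0.22 M | 0.150 M | 0.150 M (fed, over 6.40 h) | 0.150 M | 0.150 M |
| remark | run made earlier | run made earlier | run made earlier | run made earlier | one stirred flow tank at steady state, fed with the mixture as stated, mean residence time 80.0 h | a stirred flask in which G is dosed at a steady rate over 6.40 h without added volume, worked up at 8.0 h | everything together in a closed stirred flask, run for 8.0 h | a single well-mixed tank run continuously and read at steady state, 8.0 h in it on average |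
| time |  |  |  |  |  | 8.0 h | 8.0 h |  |

- order of the set-ups by the share of Q in all that became Q or J, at the outlet or at the end, highest first (maple / birch / elm / larch)
- share of Q in all that became Q or J, at the outlet or at the end, maple
- share of Q in all that became Q or J, at the outlet or at the end, birch
- share of Q in all that became Q or J, at the outlet or at the end, elm
- share of Q in all that became Q or J, at the outlet or at the end, larch

| run | time / h | Q / % | J / % |
|---|---|---|---|
| zeta | 0.417 | 0 | 2.3 |
| zeta | 0.667 | 0 | 0.6 |
| zeta | 1.33 | 0 | 0.1 |
| zeta | 2.50 | 0.6 | 6.6 |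
| zeta | 5.00 | 2.6 | 10.7 |
| theta | 0.667 | 0 | 0 |
| theta | 1.33 | 0 | 0 |
| theta | 2.50 | 0.9 | 3.8 |
| theta | 4.00 | 1.5 | 4.7 |
| theta | 8.00 | 7.5 | 11.5 |
| gamma | 0.667 | 0 | 1.3 |
| gamma | 1.33 | 2.1 | 0 |
| gamma | 2.50 | 2.4 | 5.3 |
| gamma | 4.00 | 3.4 | 7.2 |
| gamma | 8.00 | 6.6 | 14.2 |
| eta | 0.667 | 0.6 | 0.5 |
| eta | 2.00 | 0.5 | 6.4 |
| eta | 4.00 | 2.0 | 8.7 |
| eta | 6.00 | 5.6 | 12.6 |
| eta | 8.00 | 7.3 | 15.7 |

(readings scatter by 1 percentage point)

- in percentages every species weighs as the D in it: one J counts as two
- the stated concentrations are those of everything mixed, before any reaction; amounts are the same in each set-up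
- the numbers in the tables scatter with a standard deviation of 1 percentage point
- candidate steps: D <-> X; G -> L; X + L -> Q; D + X -> J
- the feed brings no volume worth counting
- the earlier runs were made in a closed, stirred flask

In the candidate steps, Q and J both draw on X, so X cancels from their ratio, which then follows L against D. L is made from G, so while G and D stay near their charges, L rises with time and with the charge of G. Q over J at time t in a closed flask should therefore be the charge ratio G/D times t times one constant. But the early Q readings are of the size of the scatter, 1 percentage point, so the 8.00 h readings serve. Theta gives 0.0272 h⁻¹, gamma 0.0290 h⁻¹ and eta 0.0264 h⁻¹. Their mean, a reading of 0.0275 h⁻¹, is the partition clock: the rise of Q over J per hour and per unit of G/D, which makes Q over J a selectivity factor that grows with time.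

Elm has the zeta charge, so its Q over J should reach 0.331, a share of 24.8%. Birch receives its G over 6.40 h, so it should lie lower, and the tanks, where L stands at one steady level, should lie higher, with maple, at 80.0 h, first.

The forecast gives maple > larch > elm > birch, with 70% for maple, 14% for birch, 29% for elm and 47% for larch, on the ground that “selectivity depends only on L/D”.

The flask gives maple > larch > elm > birch: maple 66.5%, birch 13.5%, elm 25.8%, larch 33.6%.

    D ⇌ X (K = 0.140, k = 4.90 × 10⁻⁴ min⁻¹)
    G → L (k = 0.00150 min⁻¹)
    X + L → Q (k = 0.130 M⁻¹ min⁻¹)
    D + X → J (k = 0.0920 M⁻¹ min⁻¹)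

Elm ends with Q at 5.99% and J at 17.3% of the D charged, a ratio of 0.346 against the clock's 0.331. In birch, G enters evenly over 6.40 h, so L summed over the 8.0 h should come to about 0.413 of elm's sum. The clock then gives birch a ratio of 0.137, a share of 12.0%, and birch stands at 13.5%.

The earlier runs and the new flask come from a simulation on assumed constants, and the scatter is random.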